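**Plan**

- Numbering (drimane type): C4 = CMe2, C5=C6 = the alkene of ring B, C8 = CH(CH3), C9 = quaternary C(CH3)(C11H2–aryl), C10 = ring-fusion CH; aryl carbons C1' (benzylic) to C6'.
- Ring B is a cyclohexene, and C7–C8 and C9–C10 are the two ring bonds once removed from its C5=C6 alkene. Cutting both is a retro-[4+2] step that leaves ring A as 6,6-dimethyl-1-vinylcyclohexene and an (E)-2-(arylmethyl)but-2-enal, whose formyl group stands in for the C9 methyl.
- Other cuts: the aryl O–SO3H bond, the C3'–CHO bond ortho to the phenol and the two O–benzyl bonds (late); the enal C=C (Wittig), C11–C9 (ylide alkylation) and the vinyl–ring bond of the diene (cross-coupling) (early).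
- Forward: ring A is bought as 2,2-dimethylcyclohexanone and made into the diene; the arene of 2,4,5-trihydroxybenzaldehyde is elaborated to the enal; ring B, the only ring made, closes in the cycloaddition; CHO→CH3, ortho-formylation, sulfation and debenzylation finish.
- Stereochemistry: C8, C9 and C10 all arise in the cycloaddition. C8/C9 comes from the E geometry of the enal, C10/C9 from the formyl-endo transition state, the absolute sense from a chiral oxazaborolidinium catalyst; no later step touches them.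

Key step: step 11

Assumption 1: the sense of induction is taken from the formyl C–H···O binding model for 2-substituted enals, on which the catalyst from (S)-α,α-diphenylprolinol should give the enantiomer drawn; if the first run shows the opposite sense, the catalyst from the (R)-amino alcohol is used and nothing else changes.

Assumption 2: the target is taken as the free hydrogen sulfate as drawn; the sulfate is carried as its sodium salt and protonated only in the last work-up.

**Route**

Step 1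
Reactants: 1 2,2-dimethylcyclohexanone
Product: 2 6,6-dimethylcyclohex-1-en-1-yl trifluoromethanesulfonate
Conditions: LiN(iPr)2, THF, −78 °C; PhNTf2, −78 °C → rt; sat. NH4Cl
Reagents that add atoms: N-phenylbis(trifluoromethanesulfonimide), O=S(=O)(N(c1ccccc1)S(=O)(=O)C(F)(F)F)C(F)(F)F
Why: Only one α-carbon of 1 carries hydrogen, so deprotonation gives a single lithium enolate, which is O-sulfonylated by PhNTf2 (enol triflate formation).

Step 2
Reactants: 2 6,6-dimethylcyclohex-1-en-1-yl trifluoromethanesulfonate; 3 4,4,5,5-tetramethyl-2-vinyl-1,3,2-dioxaborolane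
Product: 4 6,6-dimethyl-1-vinylcyclohexene
Conditions: Pd(PPh3)4 (3 mol%), K3PO4, 1,4-dioxane/H2O, 80 °C; pentane extraction, careful distillation
Reagents that add atoms: none
Why: Suzuki–Miyaura coupling of an alkenyl triflate with a vinylboronate under zerovalent palladium catalysis is routine and should give the 1,3-diene without double-bond migration.

Step 3
Reactants: 5 2,4,5-trihydroxybenzaldehyde
Product: 6 4,5-bis(benzyloxy)-2-hydroxybenzaldehyde
Conditions: BnBr (2.05 equiv), K2CO3 (2.2 equiv), DMF, 0 °C → rt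
Reagents that add atoms: benzyl bromide, BrCc1ccccc1
Why: Williamson etherification; the 2-hydroxyl is hydrogen-bonded to the formyl group and far less nucleophilic, so two equivalents of benzyl bromide should alkylate only the 4- and 5-hydroxyls.

Step 4
Reactants: 6 4,5-bis(benzyloxy)-2-hydroxybenzaldehyde
Product: 7 4,5-bis(benzyloxy)-2-(triisopropylsilyloxy)benzaldehyde
Conditions: TIPSCl, imidazole, DMAP (cat.), DMF, rt
Reagents that add atoms: chlorotriisopropylsilane, CC(C)[Si](Cl)(C(C)C)C(C)C
Why: Silylation of the remaining phenol gives a bulky aryl silyl ether that survives the hydride, ylide and Lewis-acid steps and falls off later under hot hydroxide.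

Step 5
Reactants: 7 4,5-bis(benzyloxy)-2-(triisopropylsilyloxy)benzaldehyde
Product: 8 [4,5-bis(benzyloxy)-2-(triisopropylsilyloxy)phenyl]methanol
Conditions: NaBH4, THF/MeOH, 0 °C, short contact; sat. NH4Cl
Reagents that add atoms: none
Why: Borohydride reduction of the aryl aldehyde; the low temperature, short time and bulk of the triisopropylsilyl group should prevent silyl migration from the phenol oxygen to the new alkoxide.

Step 6
Reactants: 8 [4,5-bis(benzyloxy)-2-(triisopropylsilyloxy)phenyl]methanol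
Product: 9 1,2-bis(benzyloxy)-4-(bromomethyl)-5-(triisopropylsilyloxy)benzene
Conditions: CBr4, PPh3, CH2Cl2, 0 °C; short silica plug; used at once
Reagents that add atoms: carbon tetrabromide, BrC(Br)(Br)Br
Why: Appel bromination works under neutral conditions, which suits an electron-rich benzylic bromide that ionises easily and is therefore not stored.

Step 7
Reactants: 9 1,2-bis(benzyloxy)-4-(bromomethyl)-5-(triisopropylsilyloxy)benzene; 10 methyl (triphenylphosphoranylidene)acetate (2.1 equiv)
Product: 12 methyl 3-[4,5-bis(benzyloxy)-2-(triisopropylsilyloxy)phenyl]-2-(triphenylphosphoranylidene)propanoate, via phosphonium bromide 11 (not isolated)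
Conditions: EtOAc, reflux; precipitated phosphonium salt filtered off
Reagents that add atoms: none
Why: Ester-stabilised ylides are alkylated on carbon by benzylic bromides, and the second equivalent of 10 deprotonates salt 11 (transylidation) and leaves as its own insoluble bromide; the ester ylide is chosen because the formyl ylide tends to alkylate on oxygen.

Step 8
Reactants: 12 methyl 3-[4,5-bis(benzyloxy)-2-(triisopropylsilyloxy)phenyl]-2-(triphenylphosphoranylidene)propanoate; 13 acetaldehyde
Product: 14 methyl (E)-2-{[4,5-bis(benzyloxy)-2-(triisopropylsilyloxy)phenyl]methyl}but-2-enoate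
Conditions: MeCHO (5 equiv), toluene, sealed tube, 80 °C
Reagents that add atoms: none
Why: Wittig olefination of a stabilised α-substituted ylide with an aliphatic aldehyde should be E-selective (ester trans to the new methyl), which fixes the CH3/CH2Ar cis relationship needed in the cycloaddition.

Step 9
Reactants: 14 methyl (E)-2-{[4,5-bis(benzyloxy)-2-(triisopropylsilyloxy)phenyl]methyl}but-2-enoate
Product: 15 (E)-2-{[4,5-bis(benzyloxy)-2-(triisopropylsilyloxy)phenyl]methyl}but-2-en-1-ol
Conditions: iBu2AlH (2.5 equiv), CH2Cl2, −78 °C; aq. potassium sodium tartrate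
Reagents that add atoms: none
Why: 1,2-Reduction of the enoate by the aluminium hydride gives the allylic alcohol and leaves the alkene geometry, the silyl ether and the benzyl ethers untouched.

Step 10
Reactants: 15 (E)-2-{[4,5-bis(benzyloxy)-2-(triisopropylsilyloxy)phenyl]methyl}but-2-en-1-ol
Product: 16 (E)-2-{[4,5-bis(benzyloxy)-2-(triisopropylsilyloxy)phenyl]methyl}but-2-enal
Conditions: MnO2 (activated, excess), CH2Cl2, rt
Reagents that add atoms: none
Why: Allylic oxidation with MnO2 is selective for the allylic alcohol and should give the enal without E/Z isomerisation.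

Step 11
Reactants: 4 6,6-dimethyl-1-vinylcyclohexene; 16 (E)-2-{[4,5-bis(benzyloxy)-2-(triisopropylsilyloxy)phenyl]methyl}but-2-enal
Product: 17 (1S,2R,8aR)-1-{[4,5-bis(benzyloxy)-2-(triisopropylsilyloxy)phenyl]methyl}-2,5,5-trimethyl-1,2,3,5,6,7,8,8a-octahydronaphthalene-1-carbaldehyde
Conditions: (S)-1-(2-methylphenyl)-3,3-diphenyltetrahydro-1H,3H-pyrrolo[1,2-c][1,3,2]oxazaborole (C24H24BNO) protonated with HN(SO2CF3)2 (20 mol%), CH2Cl2, −78 → −20 °C, diene in excess
Reagents that add atoms: none
Why: The protonated oxazaborolidine binds the formyl oxygen of the s-trans enal 16 and lowers its LUMO, and the s-cis diene 4 then adds in a concerted, asynchronous [4+2] cycloaddition, suprafacial on both partners, in which the β-carbon bonds to the vinyl CH2 (C7–C8) ahead of the α-carbon to the ring terminus (C9–C10). The closest known reactions are Lewis-acid- and oxazaborolidinium-catalysed Diels–Alder reactions of 1-vinylcyclohexenes with 2-substituted enals such as tiglic aldehyde. Ring B closes by this intermolecular [4+2] annulation, both of its new bonds forming in the one step and its alkene appearing at C5=C6, while ring A arrives ready-made. C8 relative to C9 follows from the E geometry of 16 (CH3 cis to CH2Ar, trans to CHO); C10 relative to C9 follows from the formyl-endo transition state, which puts CHO cis to C1 and trans to H-10; the absolute configuration at C9 is set by the catalyst, one phenyl group of which covers one face of the bound enal. The step needs ortho regiochemistry, endo topology and one π-face: the first should come from the unhindered CH2 terminus of 4 pairing with the electrophilic β-carbon, the second from secondary overlap of the coordinated carbonyl with the diene, the third from the catalyst. The gem-dimethyl group next to C5 disfavours the s-trans rotamer of 4 and so keeps the diene in its reactive form.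

Step 12
Reactants: 17 (1S,2R,8aR)-1-{[4,5-bis(benzyloxy)-2-(triisopropylsilyloxy)phenyl]methyl}-2,5,5-trimethyl-1,2,3,5,6,7,8,8a-octahydronaphthalene-1-carbaldehyde
Product: 19 4,5-bis(benzyloxy)-2-{[(1R,2R,8aS)-1,2,5,5-tetramethyl-1,2,3,5,6,7,8,8a-octahydronaphthalen-1-yl]methyl}phenol, via hydrazone 18 (not isolated)
Conditions: N2H4·H2O (excess), diethylene glycol, 130 °C; then KOH, 200 °C, N2; cold 1 M HCl
Reagents that add atoms: none
Why: Wolff–Kishner reduction (Huang-Minlon procedure) turns the neopentyl formyl group into the C9 methyl through hydrazone 18 and loss of N2, and hydroxide at 200 °C also cleaves the aryl O–Si bond; the benzyl ethers, the alkene and the stereocentres (C9 has no α-hydrogen) should be unaffected.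

Step 13
Reactants: 19 4,5-bis(benzyloxy)-2-{[(1R,2R,8aS)-1,2,5,5-tetramethyl-1,2,3,5,6,7,8,8a-octahydronaphthalen-1-yl]methyl}phenol
Product: 20 2,3-bis(benzyloxy)-6-hydroxy-5-{[(1R,2R,8aS)-1,2,5,5-tetramethyl-1,2,3,5,6,7,8,8a-octahydronaphthalen-1-yl]methyl}benzaldehyde
Conditions: MgCl2, Et3N, (CH2O)n, MeCN, reflux; 1 M HCl
Reagents that add atoms: paraformaldehyde (formaldehyde), C=O
Why: In the magnesium-mediated ortho-formylation the magnesium phenoxide delivers formaldehyde to the only free ortho position (C3', between OH and OBn), and a second formaldehyde oxidises the hydroxymethyl intermediate to the salicylaldehyde.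

Step 14
Reactants: 20 2,3-bis(benzyloxy)-6-hydroxy-5-{[(1R,2R,8aS)-1,2,5,5-tetramethyl-1,2,3,5,6,7,8,8a-octahydronaphthalen-1-yl]methyl}benzaldehyde
Product: 22 sodium 3,4-bis(benzyloxy)-2-formyl-6-{[(1R,2R,8aS)-1,2,5,5-tetramethyl-1,2,3,5,6,7,8,8a-octahydronaphthalen-1-yl]methyl}phenyl sulfate, via pyridinium aryl sulfate 21 (not isolated)
Conditions: SO3·pyridine (5 equiv), pyridine, 60 °C; aq. NaHCO3; reversed-phase (C18) chromatography
Reagents that add atoms: sulfur trioxide–pyridine complex, O=S(=O)=O.c1ccncc1; sodium hydrogen carbonate, [Na+].OC(=O)[O-]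
Why: O-Sulfation with SO3·pyridine can only occur at the single free hydroxyl, warming overcomes its hydrogen bond to the formyl group, and the sulfate monoester is kept as its base-stable sodium salt.

Step 15
Reactants: 22 sodium 3,4-bis(benzyloxy)-2-formyl-6-{[(1R,2R,8aS)-1,2,5,5-tetramethyl-1,2,3,5,6,7,8,8a-octahydronaphthalen-1-yl]methyl}phenyl sulfate
Product: 24 2-formyl-3,4-dihydroxy-6-{[(1R,2R,8aS)-1,2,5,5-tetramethyl-1,2,3,5,6,7,8,8a-octahydronaphthalen-1-yl]methyl}phenyl hydrogen sulfate, via sodium salt 23 (not isolated)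
Conditions: H2 (1 atm), Pd/C (10 wt%), EtOAc/MeOH, rt, stopped at full debenzylation; filter; HCl aq. (1.0 equiv), 0 °C; C18 desalting, lyophilise
Reagents that add atoms: none
Why: Hydrogenolysis of the two aryl benzyl ethers over Pd/C should be much faster than hydrogenation of the hindered trisubstituted C5=C6 alkene or the chelated aryl aldehyde, the sulfate anion is inert, and one equivalent of cold acid then gives the hydrogen sulfate.

**Compound list**

1 | 2,2-dimethylcyclohexanone | CC1(C)CCCCC1=O | starting material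
2 | 6,6-dimethylcyclohex-1-en-1-yl trifluoromethanesulfonate | CC1(C)CCCC=C1OS(=O)(=O)C(F)(F)F | intermediate
3 | 4,4,5,5-tetramethyl-2-vinyl-1,3,2-dioxaborolane (vinylboronic acid pinacol ester) | C=CB1OC(C)(C)C(C)(C)O1 | starting material
4 | 6,6-dimethyl-1-vinylcyclohexene | C=CC1=CCCCC1(C)C | intermediate
5 | 2,4,5-trihydroxybenzaldehyde | O=Cc1cc(O)c(O)cc1O | starting material
6 | 4,5-bis(benzyloxy)-2-hydroxybenzaldehyde | O=Cc1cc(OCc2ccccc2)c(OCc2ccccc2)cc1O | intermediate
7 | 4,5-bis(benzyloxy)-2-(triisopropylsilyloxy)benzaldehyde | O=Cc1cc(OCc2ccccc2)c(OCc2ccccc2)cc1O[Si](C(C)C)(C(C)C)C(C)C | intermediate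
8 | [4,5-bis(benzyloxy)-2-(triisopropylsilyloxy)phenyl]methanol | OCc1cc(OCc2ccccc2)c(OCc2ccccc2)cc1O[Si](C(C)C)(C(C)C)C(C)C | intermediate
9 | 1,2-bis(benzyloxy)-4-(bromomethyl)-5-(triisopropylsilyloxy)benzene | BrCc1cc(OCc2ccccc2)c(OCc2ccccc2)cc1O[Si](C(C)C)(C(C)C)C(C)C | intermediate
10 | methyl (triphenylphosphoranylidene)acetate | COC(=O)C=P(c1ccccc1)(c1ccccc1)c1ccccc1 | starting material
11 | {3-[4,5-bis(benzyloxy)-2-(triisopropylsilyloxy)phenyl]-1-methoxy-1-oxopropan-2-yl}triphenylphosphonium bromide | COC(=O)C(Cc1cc(OCc2ccccc2)c(OCc2ccccc2)cc1O[Si](C(C)C)(C(C)C)C(C)C)[P+](c1ccccc1)(c1ccccc1)c1ccccc1.[Br-] | intermediate (not isolated)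
12 | methyl 3-[4,5-bis(benzyloxy)-2-(triisopropylsilyloxy)phenyl]-2-(triphenylphosphoranylidene)propanoate | COC(=O)C(Cc1cc(OCc2ccccc2)c(OCc2ccccc2)cc1O[Si](C(C)C)(C(C)C)C(C)C)=P(c1ccccc1)(c1ccccc1)c1ccccc1 | intermediate
13 | acetaldehyde | CC=O | starting material
14 | methyl (E)-2-{[4,5-bis(benzyloxy)-2-(triisopropylsilyloxy)phenyl]methyl}but-2-enoate | C/C=C(/C(=O)OC)Cc1cc(OCc2ccccc2)c(OCc2ccccc2)cc1O[Si](C(C)C)(C(C)C)C(C)C | intermediate
15 | (E)-2-{[4,5-bis(benzyloxy)-2-(triisopropylsilyloxy)phenyl]methyl}but-2-en-1-ol | C/C=C(/CO)Cc1cc(OCc2ccccc2)c(OCc2ccccc2)cc1O[Si](C(C)C)(C(C)C)C(C)C | intermediate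
16 | (E)-2-{[4,5-bis(benzyloxy)-2-(triisopropylsilyloxy)phenyl]methyl}but-2-enal | C/C=C(/C=O)Cc1cc(OCc2ccccc2)c(OCc2ccccc2)cc1O[Si](C(C)C)(C(C)C)C(C)C | intermediate
17 | (1S,2R,8aR)-1-{[4,5-bis(benzyloxy)-2-(triisopropylsilyloxy)phenyl]methyl}-2,5,5-trimethyl-1,2,3,5,6,7,8,8a-octahydronaphthalene-1-carbaldehyde | C[C@@H]1CC=C2[C@@H](CCCC2(C)C)[C@]1(C=O)Cc1cc(OCc2ccccc2)c(OCc2ccccc2)cc1O[Si](C(C)C)(C(C)C)C(C)C | intermediate
18 | hydrazone of 17 | C[C@@H]1CC=C2[C@@H](CCCC2(C)C)[C@]1(C=NN)Cc1cc(OCc2ccccc2)c(OCc2ccccc2)cc1O[Si](C(C)C)(C(C)C)C(C)C | intermediate (not isolated)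
19 | 4,5-bis(benzyloxy)-2-{[(1R,2R,8aS)-1,2,5,5-tetramethyl-1,2,3,5,6,7,8,8a-octahydronaphthalen-1-yl]methyl}phenol | C[C@@H]1CC=C2[C@@H](CCCC2(C)C)[C@]1(C)Cc1cc(OCc2ccccc2)c(OCc2ccccc2)cc1O | intermediate
20 | 2,3-bis(benzyloxy)-6-hydroxy-5-{[(1R,2R,8aS)-1,2,5,5-tetramethyl-1,2,3,5,6,7,8,8a-octahydronaphthalen-1-yl]methyl}benzaldehyde | C[C@@H]1CC=C2[C@@H](CCCC2(C)C)[C@]1(C)Cc1cc(OCc2ccccc2)c(OCc2ccccc2)c(C=O)c1O | intermediate
21 | pyridinium 3,4-bis(benzyloxy)-2-formyl-6-{[(1R,2R,8aS)-1,2,5,5-tetramethyl-1,2,3,5,6,7,8,8a-octahydronaphthalen-1-yl]methyl}phenyl sulfate | C[C@@H]1CC=C2[C@@H](CCCC2(C)C)[C@]1(C)Cc1cc(OCc2ccccc2)c(OCc2ccccc2)c(C=O)c1OS(=O)(=O)[O-].c1cc[nH+]cc1 | intermediate (not isolated)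
22 | sodium 3,4-bis(benzyloxy)-2-formyl-6-{[(1R,2R,8aS)-1,2,5,5-tetramethyl-1,2,3,5,6,7,8,8a-octahydronaphthalen-1-yl]methyl}phenyl sulfate | C[C@@H]1CC=C2[C@@H](CCCC2(C)C)[C@]1(C)Cc1cc(OCc2ccccc2)c(OCc2ccccc2)c(C=O)c1OS(=O)(=O)[O-].[Na+] | intermediate
23 | sodium 2-formyl-3,4-dihydroxy-6-{[(1R,2R,8aS)-1,2,5,5-tetramethyl-1,2,3,5,6,7,8,8a-octahydronaphthalen-1-yl]methyl}phenyl sulfate | C[C@@H]1CC=C2[C@@H](CCCC2(C)C)[C@]1(C)Cc1cc(O)c(O)c(C=O)c1OS(=O)(=O)[O-].[Na+] | intermediate (not isolated)
24 | 2-formyl-3,4-dihydroxy-6-{[(1R,2R,8aS)-1,2,5,5-tetramethyl-1,2,3,5,6,7,8,8a-octahydronaphthalen-1-yl]methyl}phenyl hydrogen sulfate | C[C@@H]1CC=C2[C@@H](CCCC2(C)C)[C@]1(C)Cc1cc(O)c(O)c(C=O)c1OS(=O)(=O)O | target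

**Step count**

Total: 15 steps. Longest linear sequence: 13 steps (steps 3–15, from 2,4,5-trihydroxybenzaldehyde 5); the diene branch (steps 1–2) joins at step 11.

**Steps most likely to fail**

1. Step 11. The hindered trisubstituted enal may turn over slowly on the chiral catalyst, and facial or endo/exo discrimination may be insufficient. Fallback: setting out from 4 and 16, the cycloaddition is run with an achiral Lewis acid (EtAlCl2, CH2Cl2, −78 → −40 °C), which should give the racemic endo adduct F1. Wolff–Kishner reduction as in step 12 gives the racemic phenol F2, from which any exo-derived diastereomer is removed by chromatography. Preparative HPLC on a chiral stationary phase (amylose tris(3,5-dimethylphenylcarbamate)) then separates 19 from its enantiomer F3, and the route is rejoined at 19.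

2. Step 14. The phenol is flanked on both sides and hydrogen-bonded to the formyl group, so sulfur trioxide transfer may stall, and the polar salt may be lost on purification. Fallback: from 20, the sodium phenoxide (NaH, THF, 0 °C) is treated with isobutyl chlorosulfate, a stronger sulfuryl electrophile, to give the neutral, silica-stable aryl isobutyl sulfate F4. NaI in acetone at 55 °C then removes the isobutyl group by SN2 attack at carbon and gives the sodium sulfate 22 directly.

3. Step 15. Hydrogen may add to or shift the C5=C6 alkene, or reduce the aryl aldehyde, while the benzyl ethers are cleaved. Fallback: from 20, the benzyl ethers are removed before sulfation with BCl3 and pentamethylbenzene (CH2Cl2, −78 °C) to give the trihydroxy aldehyde F5. The catechol is tied up as the di-tert-butylsilylene derivative F6 (tBu2Si(OTf)2, 2,6-lutidine, CH2Cl2, 0 °C), and the remaining phenol is sulfated as in step 14 to give the silylene-protected sodium sulfate F7. Et3N·3HF in THF then removes the silylene without hydrogen and gives sodium salt 23, which is acidified to 24 as in step 15.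

**Further compounds**

F1 | step 11 | racemic 1-{[4,5-bis(benzyloxy)-2-(triisopropylsilyloxy)phenyl]methyl}-2,5,5-trimethyl-1,2,3,5,6,7,8,8a-octahydronaphthalene-1-carbaldehyde (17 and its enantiomer) | C[C@@H]1CC=C2[C@@H](CCCC2(C)C)[C@]1(C=O)Cc1cc(OCc2ccccc2)c(OCc2ccccc2)cc1O[Si](C(C)C)(C(C)C)C(C)C.C[C@H]1CC=C2[C@H](CCCC2(C)C)[C@@]1(C=O)Cc1cc(OCc2ccccc2)c(OCc2ccccc2)cc1O[Si](C(C)C)(C(C)C)C(C)C
F2 | step 11 | racemic 4,5-bis(benzyloxy)-2-[(1,2,5,5-tetramethyl-1,2,3,5,6,7,8,8a-octahydronaphthalen-1-yl)methyl]phenol (19 and its enantiomer) | C[C@@H]1CC=C2[C@@H](CCCC2(C)C)[C@]1(C)Cc1cc(OCc2ccccc2)c(OCc2ccccc2)cc1O.C[C@H]1CC=C2[C@H](CCCC2(C)C)[C@@]1(C)Cc1cc(OCc2ccccc2)c(OCc2ccccc2)cc1O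
F3 | step 11 | 4,5-bis(benzyloxy)-2-{[(1S,2S,8aR)-1,2,5,5-tetramethyl-1,2,3,5,6,7,8,8a-octahydronaphthalen-1-yl]methyl}phenol (enantiomer of 19) | C[C@H]1CC=C2[C@H](CCCC2(C)C)[C@@]1(C)Cc1cc(OCc2ccccc2)c(OCc2ccccc2)cc1O
F4 | step 14 | 3,4-bis(benzyloxy)-2-formyl-6-{[(1R,2R,8aS)-1,2,5,5-tetramethyl-1,2,3,5,6,7,8,8a-octahydronaphthalen-1-yl]methyl}phenyl 2-methylpropyl sulfate | C[C@@H]1CC=C2[C@@H](CCCC2(C)C)[C@]1(C)Cc1cc(OCc2ccccc2)c(OCc2ccccc2)c(C=O)c1OS(=O)(=O)OCC(C)C
F5 | step 15 | 2,3,6-trihydroxy-5-{[(1R,2R,8aS)-1,2,5,5-tetramethyl-1,2,3,5,6,7,8,8a-octahydronaphthalen-1-yl]methyl}benzaldehyde | C[C@@H]1CC=C2[C@@H](CCCC2(C)C)[C@]1(C)Cc1cc(O)c(O)c(C=O)c1O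
F6 | step 15 | 2,2-di-tert-butyl-5-hydroxy-6-{[(1R,2R,8aS)-1,2,5,5-tetramethyl-1,2,3,5,6,7,8,8a-octahydronaphthalen-1-yl]methyl}-1,3,2-benzodioxasilole-4-carbaldehyde | C[C@@H]1CC=C2[C@@H](CCCC2(C)C)[C@]1(C)Cc1cc2O[Si](C(C)(C)C)(C(C)(C)C)Oc2c(C=O)c1O
F7 | step 15 | sodium 2,2-di-tert-butyl-4-formyl-6-{[(1R,2R,8aS)-1,2,5,5-tetramethyl-1,2,3,5,6,7,8,8a-octahydronaphthalen-1-yl]methyl}-1,3,2-benzodioxasilol-5-yl sulfate | C[C@@H]1CC=C2[C@@H](CCCC2(C)C)[C@]1(C)Cc1cc2O[Si](C(C)(C)C)(C(C)(C)C)Oc2c(C=O)c1OS(=O)(=O)[O-].[Na+]
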